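**Retrosynthetic overview**

1. The target comes from acid hydrolysis of four methyl enol ethers and fluoride cleavage of two aryl silyl ethers, preceded by ortho C‑butyrylation of the single free carbon of ring B.
2. The strategy rests on ring B, a hexasubstituted benzene with oxygen on C1, C3 and C5, the CH2 links to rings A and C on the two carbons flanking one C–O carbon, and butyryl on the third. It is made last by benzannulation of a ring C 3‑siloxycyclobutenone with a ring A siloxyalkyne (two new C–C bonds, then 6π closure).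
3. The cyclobutenone comes from the ring C siloxyalkyne and ketene by [2+2]. Both siloxyalkynes come from terminal alkynes by acetylide oxidation and O‑silylation, run with the acyl side chain held as its lithium enolate.
4. The alkynes come from C‑propargylation and O‑methylation of butyryl‑ and propionylfilicinic acid, themselves from phloroglucinol by Friedel–Crafts acylation and dearomatising gem‑dimethylation.
5. Ring order: rings A and C first (dearomatised phloroglucinols), then the four‑membered ring on the ring C fragment, ring B last.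

Key step: step 12

Assumption: the 6‑substituted acylfilicinic acids are drawn as 3,5‑dihydroxy‑2,5‑dienone tautomers and their bis(methyl ethers) as the 3,5‑dimethoxy isomers; a regioisomeric enol ether formed on methylation would carry the same masked triketone and converge on the same product in step 15.

Abbreviations in names: TIPS = triisopropylsilyl; "A‑methyl" = (5‑butanoyl‑2,4‑dimethoxy‑3,3‑dimethyl‑6‑oxocyclohexa‑1,4‑dien‑1‑yl)methyl; "C‑methyl" = (2,4‑dimethoxy‑3,3‑dimethyl‑6‑oxo‑5‑propanoylcyclohexa‑1,4‑dien‑1‑yl)methyl.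

**Route**

Step 1
Reactants: 1 phloroglucinol; 2 butanoyl chloride
Product: 3 1-(2,4,6-trihydroxyphenyl)butan-1-one
Conditions: AlCl3 (4 equiv), PhNO2–CH2Cl2, rt → 50 °C; then 1 M HCl
Reagents that add atoms: none
Why: Friedel–Crafts C‑acylation of phloroglucinol, where the first acyl group deactivates the ring so that monoacylation should prevail.

Step 2
Reactants: 3 1-(2,4,6-trihydroxyphenyl)butan-1-one
Product: 4 2-butanoyl-3,5-dihydroxy-4,4-dimethylcyclohexa-2,5-dien-1-one (butyrylfilicinic acid)
Conditions: NaOMe (4 equiv), MeI (excess), MeOH, 0 °C → rt; then 1 M HCl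
Reagents that add atoms: iodomethane, CI
Why: Dearomatising double C‑methylation of the acylphloroglucinol phenoxide at one of its two equivalent free ring carbons is the standard entry to acylfilicinic acids and creates no stereocentre.

Step 3
Reactants: 4 butyrylfilicinic acid; 5 propargyl bromide
Product: 6 2-butanoyl-3,5-dihydroxy-4,4-dimethyl-6-(prop-2-yn-1-yl)cyclohexa-2,5-dien-1-one
Conditions: KOH (2 equiv), 5 (1.0 equiv), H2O–MeOH, 0 °C → rt; then 1 M HCl
Reagents that add atoms: none
Why: C‑Alkylation of the cyclic β‑triketone dianion by the soft propargylic bromide in protic medium, at the only ring carbon that still bears hydrogen.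

Step 4
Reactants: 6 the C‑propargyl butyrylfilicinic acid
Product: 7 2-butanoyl-3,5-dimethoxy-4,4-dimethyl-6-(prop-2-yn-1-yl)cyclohexa-2,5-dien-1-one
Conditions: Me3SiCHN2 (excess), MeOH–PhMe, 0 °C → rt
Reagents that add atoms: (trimethylsilyl)diazomethane, C[Si](C)(C)C=[N+]=[N-]
Why: O‑Methylation of the acidic enols by a diazoalkane caps both as vinylogous methyl esters, which removes the acidic OH groups that would otherwise add to the alkyne or later destroy the ynol ether.

Step 5
Reactants: 7 the bis(methyl enol ether) alkyne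
Product: 10 2-butanoyl-3,5-dimethoxy-4,4-dimethyl-6-[3-(triisopropylsilyloxy)prop-2-yn-1-yl]cyclohexa-2,5-dien-1-one (ring A siloxyalkyne), via dilithio acetylide enolate 8 (not isolated), via dilithio ynolate enolate 9 (not isolated)
Conditions: LiN(SiMe3)2 (2.2 equiv), THF, −78 °C; LiOOt‑Bu (1.1 equiv, from t‑BuOOH and LiN(SiMe3)2), −78 → 0 °C; i‑Pr3SiCl (1.2 equiv), −78 → 0 °C; pH 7 buffer
Reagents that add atoms: tert-butyl hydroperoxide, CC(C)(C)OO; triisopropylsilyl chloride, CC(C)[Si](Cl)(C(C)C)C(C)C
Why: Oxidation of a lithium acetylide to the lithium ynolate by lithium tert‑butyl peroxide followed by O‑silylation with the hindered chlorosilane is the known route from terminal alkynes to siloxyalkynes; the first equivalent of base turns the butanoyl ketone into its lithium enolate, which removes the more acidic α‑protons, lowers the electrophilicity of the adjacent methoxy‑enone toward the peroxide, is too hindered to be silylated by i‑Pr3SiCl and returns the ketone on buffered work‑up.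

Step 6
Reactants: 1 phloroglucinol; 11 propanoyl chloride
Product: 12 1-(2,4,6-trihydroxyphenyl)propan-1-one
Conditions: AlCl3 (4 equiv), PhNO2–CH2Cl2, rt → 50 °C; then 1 M HCl
Reagents that add atoms: none
Why: Friedel–Crafts monoacylation as in step 1.

Step 7
Reactants: 12 1-(2,4,6-trihydroxyphenyl)propan-1-one
Product: 13 3,5-dihydroxy-4,4-dimethyl-2-propanoylcyclohexa-2,5-dien-1-one (propionylfilicinic acid)
Conditions: NaOMe (4 equiv), MeI (excess), MeOH, 0 °C → rt; then 1 M HCl
Reagents that add atoms: iodomethane, CI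
Why: Dearomatising gem‑dimethylation as in step 2.

Step 8
Reactants: 13 propionylfilicinic acid; 5 propargyl bromide
Product: 14 3,5-dihydroxy-4,4-dimethyl-2-propanoyl-6-(prop-2-yn-1-yl)cyclohexa-2,5-dien-1-one
Conditions: KOH (2 equiv), 5 (1.0 equiv), H2O–MeOH, 0 °C → rt; then 1 M HCl
Reagents that add atoms: none
Why: C‑Alkylation of the β‑triketone dianion at its only free ring carbon, as in step 3.

Step 9
Reactants: 14 the C‑propargyl propionylfilicinic acid
Product: 15 3,5-dimethoxy-4,4-dimethyl-2-propanoyl-6-(prop-2-yn-1-yl)cyclohexa-2,5-dien-1-one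
Conditions: Me3SiCHN2 (excess), MeOH–PhMe, 0 °C → rt
Reagents that add atoms: (trimethylsilyl)diazomethane, C[Si](C)(C)C=[N+]=[N-]
Why: Diazoalkane O‑methylation of both enols, as in step 4.

Step 10
Reactants: 15 the bis(methyl enol ether) alkyne
Product: 18 3,5-dimethoxy-4,4-dimethyl-2-propanoyl-6-[3-(triisopropylsilyloxy)prop-2-yn-1-yl]cyclohexa-2,5-dien-1-one (ring C siloxyalkyne), via dilithio acetylide enolate 16 (not isolated), via dilithio ynolate enolate 17 (not isolated)
Conditions: LiN(SiMe3)2 (2.2 equiv), THF, −78 °C; LiOOt‑Bu (1.1 equiv, from t‑BuOOH and LiN(SiMe3)2), −78 → 0 °C; i‑Pr3SiCl (1.2 equiv), −78 → 0 °C; pH 7 buffer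
Reagents that add atoms: tert-butyl hydroperoxide, CC(C)(C)OO; triisopropylsilyl chloride, CC(C)[Si](Cl)(C(C)C)C(C)C
Why: Acetylide oxidation to the ynolate and O‑silylation with the propanoyl group protected in the flask as its lithium enolate, as in step 5.

Step 11
Reactants: 18 ring C siloxyalkyne
Product: 19 2-[(C‑methyl)]-3-(triisopropylsilyloxy)cyclobut-2-en-1-one, i.e. the cyclobutenone carrying the ring C methylene on C2, OTIPS on C3 and CH2 at C4
Conditions: ketene (gas, excess), CH2Cl2, 0 °C → rt; chromatography on Et3N‑deactivated silica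
Reagents that add atoms: ketene, C=C=O
Why: Thermal [2+2] cycloaddition of ketene with an electron‑rich siloxyalkyne, in which the alkyne carbon β to oxygen (the one bearing the ring C methylene) bonds to the ketene carbonyl carbon and so gives the 2‑alkyl‑3‑siloxycyclobutenone regioisomer.

Step 12
Reactants: 10 ring A siloxyalkyne; 19 ring C 3‑siloxycyclobutenone
Product: 24 2-(A‑methyl)-4-(C‑methyl)-3,5-bis(triisopropylsilyloxy)phenol (ring B phenol with H at C6), via vinylketene 20 (not isolated), via vinylcyclobutenone 21 (not isolated), via dienylketene 22 (not isolated), via cyclohexadienone 23 (not isolated)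
Conditions: 10 (1.0 equiv), 19 (1.1 equiv), PhMe (0.1 M), argon, 80 °C, then 110 °C
Reagents that add atoms: none
Why: Heating opens cyclobutenone 19 by conrotatory 4π electrocyclic ring opening to the (2‑siloxyvinyl)ketene 20, whose ketene C=C adds siloxyalkyne 10 in a [2+2] cycloaddition to give 4‑vinylcyclobutenone 21; a second 4π opening gives dienylketene 22, thermal disrotatory 6π electrocyclisation joins the ketene carbon to the terminal methylene carbon to give dienone 23, and enolisation delivers phenol 24. The closest known reaction type is the Danheiser benzannulation of cyclobutenones with siloxyalkynes, which includes 3‑siloxycyclobutenones made from ketene. Ring B is the only ring closed and it closes by 6π electrocyclisation; no stereocentre remains, since the quaternary carbon of 21 is transient. The step needs regioselectivity in the [2+2] event, and the ynol ether polarity secures it: the carbon β to oxygen, carrying the ring A methylene, bonds to the electrophilic ketene carbonyl carbon, which places the two methylene‑linked rings on either side of one siloxy carbon and leaves the only ring C–H next to the new phenol. Chemoselectivity rests on the absence of free OH groups and of nucleophilic π bonds in the doubly vinylogous ester rings A and C, and release of four‑ring strain together with aromatisation should drive the cascade under neutral conditions.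

Step 13
Reactants: 24 ring B phenol; 2 butanoyl chloride
Product: 25 1-[2-hydroxy-3-(A‑methyl)-5-(C‑methyl)-4,6-bis(triisopropylsilyloxy)phenyl]butan-1-one
Conditions: TiCl4 (3 equiv), 2 (1.2 equiv), CH2Cl2, −78 → −20 °C; aq. NaHCO3/Rochelle salt
Reagents that add atoms: none
Why: Fries‑type ortho Friedel–Crafts acylation in which the titanium phenoxide formed from the free OH delivers the acyl chloride to the adjacent carbon, the only unsubstituted position of an electron‑rich trioxygenated ring; low temperature should spare the silyl and methyl enol ethers.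

Step 14
Reactants: 25 the protected ring B ketone
Product: 26 1-[2,4,6-trihydroxy-3-(A‑methyl)-5-(C‑methyl)phenyl]butan-1-one
Conditions: HF·pyridine, THF–pyridine, 0 °C → rt
Reagents that add atoms: none
Why: Fluoride cleavage of the two aryl silyl ethers under non‑basic conditions, which avoids the base‑induced retro‑Michael exchange of methylene bridges known for this compound class.

Step 15
Reactants: 26 the tetra(methyl enol ether)
Product: 27 target CNP0373153.0
Conditions: 2 M aq. HCl, THF, 40 °C
Reagents that add atoms: water, O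
Why: Acid‑catalysed hydrolysis of the four vinylogous methyl esters (addition of water, loss of methanol) unveils the enolised triketones of rings A and C, and the methylene bridges are stable to dilute acid.

**Compound list**

1 | phloroglucinol | Oc1cc(O)cc(O)c1 | starting material
2 | butanoyl chloride | CCCC(=O)Cl | starting material
3 | 1-(2,4,6-trihydroxyphenyl)butan-1-one | CCCC(=O)c1c(O)cc(O)cc1O | intermediate
4 | 2-butanoyl-3,5-dihydroxy-4,4-dimethylcyclohexa-2,5-dien-1-one | CCCC(=O)C1=C(O)C(C)(C)C(O)=CC1=O | intermediate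
5 | propargyl bromide | BrCC#C | starting material
6 | 2-butanoyl-3,5-dihydroxy-4,4-dimethyl-6-(prop-2-yn-1-yl)cyclohexa-2,5-dien-1-one | CCCC(=O)C1=C(O)C(C)(C)C(O)=C(CC#C)C1=O | intermediate
7 | 2-butanoyl-3,5-dimethoxy-4,4-dimethyl-6-(prop-2-yn-1-yl)cyclohexa-2,5-dien-1-one | CCCC(=O)C1=C(OC)C(C)(C)C(OC)=C(CC#C)C1=O | intermediate
8 | dilithio acetylide enolate of 7 (enolate geometry not defined) | [Li+].[Li+].CCC=C([O-])C1=C(OC)C(C)(C)C(OC)=C(CC#[C-])C1=O | intermediate
9 | dilithio ynolate enolate (enolate geometry not defined) | [Li+].[Li+].CCC=C([O-])C1=C(OC)C(C)(C)C(OC)=C(CC#C[O-])C1=O | intermediate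
10 | ring A siloxyalkyne, 2-butanoyl-3,5-dimethoxy-4,4-dimethyl-6-[3-(triisopropylsilyloxy)prop-2-yn-1-yl]cyclohexa-2,5-dien-1-one | CCCC(=O)C1=C(OC)C(C)(C)C(OC)=C(CC#CO[Si](C(C)C)(C(C)C)C(C)C)C1=O | intermediate
11 | propanoyl chloride | CCC(=O)Cl | starting material
12 | 1-(2,4,6-trihydroxyphenyl)propan-1-one | CCC(=O)c1c(O)cc(O)cc1O | intermediate
13 | 3,5-dihydroxy-4,4-dimethyl-2-propanoylcyclohexa-2,5-dien-1-one | CCC(=O)C1=C(O)C(C)(C)C(O)=CC1=O | intermediate
14 | 3,5-dihydroxy-4,4-dimethyl-2-propanoyl-6-(prop-2-yn-1-yl)cyclohexa-2,5-dien-1-one | CCC(=O)C1=C(O)C(C)(C)C(O)=C(CC#C)C1=O | intermediate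
15 | 3,5-dimethoxy-4,4-dimethyl-2-propanoyl-6-(prop-2-yn-1-yl)cyclohexa-2,5-dien-1-one | CCC(=O)C1=C(OC)C(C)(C)C(OC)=C(CC#C)C1=O | intermediate
16 | dilithio acetylide enolate of 15 (enolate geometry not defined) | [Li+].[Li+].CC=C([O-])C1=C(OC)C(C)(C)C(OC)=C(CC#[C-])C1=O | intermediate
17 | dilithio ynolate enolate (enolate geometry not defined) | [Li+].[Li+].CC=C([O-])C1=C(OC)C(C)(C)C(OC)=C(CC#C[O-])C1=O | intermediate
18 | ring C siloxyalkyne, 3,5-dimethoxy-4,4-dimethyl-2-propanoyl-6-[3-(triisopropylsilyloxy)prop-2-yn-1-yl]cyclohexa-2,5-dien-1-one | CCC(=O)C1=C(OC)C(C)(C)C(OC)=C(CC#CO[Si](C(C)C)(C(C)C)C(C)C)C1=O | intermediate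
19 | ring C cyclobutenone, 2-(C‑methyl)-3-(triisopropylsilyloxy)cyclobut-2-en-1-one | CC(C)[Si](OC1=C(CC2=C(OC)C(C)(C)C(OC)=C(C(=O)CC)C2=O)C(=O)C1)(C(C)C)C(C)C | intermediate
20 | vinylketene, 2-(C‑methyl)-3-(triisopropylsilyloxy)buta-1,3-dien-1-one | O=C=C(CC1=C(OC)C(C)(C)C(OC)=C(C(=O)CC)C1=O)C(=C)O[Si](C(C)C)(C(C)C)C(C)C | intermediate
21 | vinylcyclobutenone (racemic), 2-(A‑methyl)-4-(C‑methyl)-3-(triisopropylsilyloxy)-4-[1-(triisopropylsilyloxy)vinyl]cyclobut-2-en-1-one | O=C1C(CC2=C(OC)C(C)(C)C(OC)=C(C(=O)CCC)C2=O)=C(O[Si](C(C)C)(C(C)C)C(C)C)C1(CC3=C(OC)C(C)(C)C(OC)=C(C(=O)CC)C3=O)C(=C)O[Si](C(C)C)(C(C)C)C(C)C | intermediate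
22 | dienylketene, 2-(A‑methyl)-4-(C‑methyl)-3,5-bis(triisopropylsilyloxy)hexa-1,3,5-trien-1-one, ketene and siloxyvinyl groups cis on the central double bond | O=C=C(CC1=C(OC)C(C)(C)C(OC)=C(C(=O)CCC)C1=O)/C(O[Si](C(C)C)(C(C)C)C(C)C)=C(CC2=C(OC)C(C)(C)C(OC)=C(C(=O)CC)C2=O)\C(=C)O[Si](C(C)C)(C(C)C)C(C)C | intermediate
23 | cyclohexadienone, 2-(A‑methyl)-4-(C‑methyl)-3,5-bis(triisopropylsilyloxy)cyclohexa-2,4-dien-1-one | O=C1CC(O[Si](C(C)C)(C(C)C)C(C)C)=C(CC2=C(OC)C(C)(C)C(OC)=C(C(=O)CC)C2=O)C(O[Si](C(C)C)(C(C)C)C(C)C)=C1CC3=C(OC)C(C)(C)C(OC)=C(C(=O)CCC)C3=O | intermediate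
24 | ring B phenol, 2-(A‑methyl)-4-(C‑methyl)-3,5-bis(triisopropylsilyloxy)phenol | Oc1cc(O[Si](C(C)C)(C(C)C)C(C)C)c(CC2=C(OC)C(C)(C)C(OC)=C(C(=O)CC)C2=O)c(O[Si](C(C)C)(C(C)C)C(C)C)c1CC3=C(OC)C(C)(C)C(OC)=C(C(=O)CCC)C3=O | intermediate
25 | 1-[2-hydroxy-3-(A‑methyl)-5-(C‑methyl)-4,6-bis(triisopropylsilyloxy)phenyl]butan-1-one | CCCC(=O)c1c(O)c(CC2=C(OC)C(C)(C)C(OC)=C(C(=O)CCC)C2=O)c(O[Si](C(C)C)(C(C)C)C(C)C)c(CC3=C(OC)C(C)(C)C(OC)=C(C(=O)CC)C3=O)c1O[Si](C(C)C)(C(C)C)C(C)C | intermediate
26 | 1-[2,4,6-trihydroxy-3-(A‑methyl)-5-(C‑methyl)phenyl]butan-1-one | CCCC(=O)c1c(O)c(CC2=C(OC)C(C)(C)C(OC)=C(C(=O)CCC)C2=O)c(O)c(CC3=C(OC)C(C)(C)C(OC)=C(C(=O)CC)C3=O)c1O | intermediate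
27 | CNP0373153.0: butyrylphloroglucinol ring B linked by CH2 to butyrylfilicinic acid ring A and by CH2 to propionylfilicinic acid ring C (no stereocentres) | CCCC(=O)C1=C(O)C(C)(C)C(O)=C(Cc2c(O)c(CC3=C(O)C(C)(C)C(O)=C(C(=O)CC)C3=O)c(O)c(C(=O)CCC)c2O)C1=O | target

**Step count and risks**

Total steps: 15. Longest linear sequence: 10 steps (steps 6–15, phloroglucinol to target through the ring C fragment); the ring A branch (steps 1–5) joins at step 12.

Steps most likely to fail:

1. Step 12 (key benzannulation). The vinylketene may be consumed before it meets the alkyne, by capture through the neighbouring ring C dienone oxygen, by ketene dimerisation or by O‑acylation of the product phenol. The siloxyalkyne may also isomerise to a silylketene by thermal silyl shift, or the cascade may stall at the crowded vinylcyclobutenone. Fallback with known chemistry and a different bond construction: the classical stepwise alkaline formaldehyde condensation. It sets out from 3 and 4, which with aqueous formaldehyde in dilute KOH at 0 °C should give the two‑ring compound 2-butanoyl-6-[(3-butanoyl-2,4,6-trihydroxyphenyl)methyl]-3,5-dihydroxy-4,4-dimethylcyclohexa-2,5-dien-1-one F1. A second condensation of F1 with 13 and formaldehyde under the same conditions comes back to the route at 27. This gives up bridge fidelity: symmetric homologues from methylene exchange would have to be removed by chromatography, and exchange is limited by low temperature and short contact with base.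

2. Step 5 (and its twin, step 10). Oxygen transfer to the side‑chain enolate, or addition of the peroxide or the acetylide to the methoxy‑dienone, may compete with oxidation of the acetylide. Fallback: build the ynol ether on an acyl‑free ring and add the acyl group afterwards. It sets out from 1, which with NaOMe/MeI should give filicinic acid F2. C‑propargylation with 5 (aq. KOH) gives 3,5-dihydroxy-4,4-dimethyl-2-(prop-2-yn-1-yl)cyclohexa-2,5-dien-1-one F3, and diazoalkane methylation gives 3,5-dimethoxy-4,4-dimethyl-2-(prop-2-yn-1-yl)cyclohexa-2,5-dien-1-one F4. F4 has neither an enolisable ketone nor a doubly activated enone, so acetylide oxidation with LiOOt‑Bu and silylation should give 3,5-dimethoxy-4,4-dimethyl-2-[3-(triisopropylsilyloxy)prop-2-yn-1-yl]cyclohexa-2,5-dien-1-one F5. Vinylic lithiation of the vinylogous ester between C=O and C–OMe with lithium 2,2,6,6-tetramethylpiperidide (THF, −78 °C) and trapping with N‑methoxy‑N‑methylbutanamide comes back to the route at 10; the propanamide analogue gives 18 from the same F5.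

3. Step 13 (ring B butyrylation). The Lewis acid may strip methyl enol ethers or silyl ethers, O‑acylation may occur without migration to carbon, or ipso attack on ring B may cleave a methylene bridge. Fallback free of strong Lewis acid, setting out from 24: Casnati–Skattebøl ortho‑formylation (MgCl2, Et3N, paraformaldehyde, THF, reflux) should give 2-hydroxy-3-(A‑methyl)-5-(C‑methyl)-4,6-bis(triisopropylsilyloxy)benzaldehyde F6. Aldehyde‑selective allylboration with allylboronic acid pinacol ester gives the racemic homoallylic alcohol 1-[2-hydroxy-3-(A‑methyl)-5-(C‑methyl)-4,6-bis(triisopropylsilyloxy)phenyl]but-3-en-1-ol F7. MnO2 oxidation gives 1-[2-hydroxy-3-(A‑methyl)-5-(C‑methyl)-4,6-bis(triisopropylsilyloxy)phenyl]but-3-en-1-one F8, and hydrogenation of the terminal alkene (H2, Pd/C, EtOAc) comes back to the route at 25.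

**Further compounds**

F1 | step 12 | 2-butanoyl-6-[(3-butanoyl-2,4,6-trihydroxyphenyl)methyl]-3,5-dihydroxy-4,4-dimethylcyclohexa-2,5-dien-1-one | CCCC(=O)C1=C(O)C(C)(C)C(O)=C(Cc2c(O)cc(O)c(C(=O)CCC)c2O)C1=O
F2 | step 5 | filicinic acid, 3,5-dihydroxy-4,4-dimethylcyclohexa-2,5-dien-1-one | O=C1C=C(O)C(C)(C)C(O)=C1
F3 | step 5 | 3,5-dihydroxy-4,4-dimethyl-2-(prop-2-yn-1-yl)cyclohexa-2,5-dien-1-one | O=C1C=C(O)C(C)(C)C(O)=C1CC#C
F4 | step 5 | 3,5-dimethoxy-4,4-dimethyl-2-(prop-2-yn-1-yl)cyclohexa-2,5-dien-1-one | COC1=CC(=O)C(CC#C)=C(OC)C1(C)C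
F5 | step 5 | 3,5-dimethoxy-4,4-dimethyl-2-[3-(triisopropylsilyloxy)prop-2-yn-1-yl]cyclohexa-2,5-dien-1-one | COC1=CC(=O)C(CC#CO[Si](C(C)C)(C(C)C)C(C)C)=C(OC)C1(C)C
F6 | step 13 | 2-hydroxy-3-(A‑methyl)-5-(C‑methyl)-4,6-bis(triisopropylsilyloxy)benzaldehyde | O=Cc1c(O)c(CC2=C(OC)C(C)(C)C(OC)=C(C(=O)CCC)C2=O)c(O[Si](C(C)C)(C(C)C)C(C)C)c(CC3=C(OC)C(C)(C)C(OC)=C(C(=O)CC)C3=O)c1O[Si](C(C)C)(C(C)C)C(C)C
F7 | step 13 | 1-[2-hydroxy-3-(A‑methyl)-5-(C‑methyl)-4,6-bis(triisopropylsilyloxy)phenyl]but-3-en-1-ol (racemic) | C=CCC(O)c1c(O)c(CC2=C(OC)C(C)(C)C(OC)=C(C(=O)CCC)C2=O)c(O[Si](C(C)C)(C(C)C)C(C)C)c(CC3=C(OC)C(C)(C)C(OC)=C(C(=O)CC)C3=O)c1O[Si](C(C)C)(C(C)C)C(C)C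
F8 | step 13 | 1-[2-hydroxy-3-(A‑methyl)-5-(C‑methyl)-4,6-bis(triisopropylsilyloxy)phenyl]but-3-en-1-one | C=CCC(=O)c1c(O)c(CC2=C(OC)C(C)(C)C(OC)=C(C(=O)CCC)C2=O)c(O[Si](C(C)C)(C(C)C)C(C)C)c(CC3=C(OC)C(C)(C)C(OC)=C(C(=O)CC)C3=O)c1O[Si](C(C)C)(C(C)C)C(C)C
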